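**Retrosynthetic overview**

1. Locants follow the seco-eudesmane skeleton: C1 = OCH2 terminus, C4 = side-chain CH(CH3), C5=C10 = ring olefin (C14 methyl on C10), C6 = ring CH–O–acyl, C7 = ring-fusion CH, C8 = lactone CH–O, C9 = ring CH2, C11=C13 = exo-methylene, C12 = lactone C=O. Target 24 ⇐ diol 23 (both isobutyrates put on last) ⇐ silyl ether 22.
2. 22 ⇐ triene lactone 21 by ring-closing olefin metathesis that forms the tetrasubstituted C5=C10 double bond; the carbocycle is the last ring made.
3. Enabling feature: in 21 the cis-β,γ-disubstituted γ-lactone ring (O–C12–C11–C7–C8) holds the C8 methallyl arm and the C7 arm (C6 carbinol, C5 methylidene) on one face, six atoms apart. The third 1,1-disubstituted olefin (C11=C13) is conjugated to C12=O and could only close to a bridgehead olefin or a four-membered ring.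
4. 21 ⇐ invertive lactone transfer (O6 → O8, corrects C8) from the mesylate of 6,12-lactone 18 ⇐ CrCl2-mediated Barbier union of bromomethylbutenolide 14 (temporary first ring, built on the C6 carbinol) with 3-methylbut-3-enal 16.
5. 14 ⇐ asymmetric alkynylation of enal 7 (sets C6), trans-hydroalumination/iodination, carbonylative lactonisation; 7 ⇐ (S)-citronellal (C4). Ring order: butenolide → relocated cis-lactone → cyclohexene.

Key step: step 14

Remark: the (S,S) ligand in step 6 is assumed to direct alkynyl transfer to the Si face of 7, giving the (4R)-carbinol 10; if the sense of induction is the opposite, the (R,R) ligand is used with no other change.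

**Route**

Step 1
Reactants: 1 (S)-citronellal
Product: 2 (6S)-8,8-dimethoxy-2,6-dimethyloct-2-ene
Conditions: HC(OMe)3, MeOH, PPTS (cat.), rt
Reagents that add atoms: trimethyl orthoformate, COC(OC)OC
Why: Acid-catalysed acetalisation with the orthoformate as methoxy source and water scavenger masks the aldehyde for the oxidative cleavage that follows, leaves the chiral-pool C4 centre untouched, and the mild catalyst avoids the carbonyl-ene cyclisation of citronellal.

Step 2
Reactants: 2 (6S)-8,8-dimethoxy-2,6-dimethyloct-2-ene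
Product: 4 (4S)-6,6-dimethoxy-4-methylhexan-1-ol, via dimethoxy aldehyde 3 (not isolated)
Conditions: O3, CH2Cl2/MeOH, -78 °C; then NaBH4, -78 °C to rt
Reagents that add atoms: ozone, [O-][O+]=O
Why: Ozonolysis of the only olefin (electron-rich, trisubstituted) with in situ borohydride reduction of the resulting aldehyde gives the primary alcohol that becomes the C1 oxygen, the acetal being inert to both reagents.

Step 3
Reactants: 4 (4S)-6,6-dimethoxy-4-methylhexan-1-ol
Product: 5 tert-butyl{[(4S)-6,6-dimethoxy-4-methylhexyl]oxy}diphenylsilane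
Conditions: TBDPSCl, imidazole, CH2Cl2, rt
Reagents that add atoms: tert-butyl(chloro)diphenylsilane, CC(C)(C)[Si](Cl)(c1ccccc1)c1ccccc1
Why: Standard silylation of a primary alcohol gives an ether that survives acid, hydride, CrCl2, hydroxide and metathesis conditions until step 15.

Step 4
Reactants: 5 tert-butyl{[(4S)-6,6-dimethoxy-4-methylhexyl]oxy}diphenylsilane
Product: 6 (3S)-6-[(tert-butyldiphenylsilyl)oxy]-3-methylhexanal
Conditions: PPTS, acetone/H2O, 50 °C
Reagents that add atoms: water, O
Why: Mild acid hydrolysis of the dimethyl acetal releases the aldehyde while the acid-stable TBDPS ether stays in place.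

Step 5
Reactants: 6 (3S)-6-[(tert-butyldiphenylsilyl)oxy]-3-methylhexanal
Product: 7 (3S)-6-[(tert-butyldiphenylsilyl)oxy]-3-methyl-2-methylidenehexanal
Conditions: aq. HCHO (37%), pyrrolidine (10 mol%), EtCO2H (10 mol%), iPrOH, 45 °C
Reagents that add atoms: formaldehyde, C=O
Why: Amine/acid-catalysed α-methylenation (Mannich condensation of the enamine with formaldehyde, then β-elimination) installs the C5 methylidene whose CH2 later leaves as ethylene; C4 is not conjugated to the iminium and keeps its configuration.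

Step 6
Reactants: 7 (3S)-6-[(tert-butyldiphenylsilyl)oxy]-3-methyl-2-methylidenehexanal; 8 tert-butyldimethyl(prop-2-yn-1-yloxy)silane
Product: 10 (4R,6S)-1-[(tert-butyldimethylsilyl)oxy]-9-[(tert-butyldiphenylsilyl)oxy]-6-methyl-5-methylidenenon-2-yn-4-ol, via zinc alkynylide 9 (not isolated)
Conditions: ZnMe2 (3 equiv), 8 (3 equiv), (S,S)-ProPhenol [2,6-bis{[(S)-2-(hydroxydiphenylmethyl)pyrrolidin-1-yl]methyl}-4-methylphenol] (20 mol%), Ph3P=O (40 mol%), toluene, 0–4 °C; aq. NH4Cl
Reagents that add atoms: none
Why: Catalytic asymmetric alkynylation of an aldehyde by an in situ zinc alkynylide inside the dinuclear zinc–ProPhenol pocket; alkynyl transfer to the Si face sets C6 under catalyst control (R in 10, the S centre of the target once the alkyne is transformed), the remote C4 centre exerting little bias.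

Step 7
Reactants: 10 (4R,6S)-1-[(tert-butyldimethylsilyl)oxy]-9-[(tert-butyldiphenylsilyl)oxy]-6-methyl-5-methylidenenon-2-yn-4-ol
Product: 12 (2Z,4S,6S)-1-[(tert-butyldimethylsilyl)oxy]-9-[(tert-butyldiphenylsilyl)oxy]-2-iodo-6-methyl-5-methylidenenon-2-en-4-ol, via cyclic vinylalanate 11 (not isolated)
Conditions: NaAlH2(OCH2CH2OCH3)2, THF, 0 °C; EtOAc quench; then I2, THF, -78 °C
Reagents that add atoms: iodine, II
Why: Hydroxyl-directed trans-hydroalumination of the propargylic alcohol (hydride to the proximal alkyne carbon, aluminium to the distal one in a five-membered alkoxyalanate) and iodinolysis with retention give the Z-iodoalkene with iodine and carbinol cis, as the lactonisation requires; C6 is untouched and the low temperature prevents β-elimination of the silyloxy group.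

Step 8
Reactants: 12 (2Z,4S,6S)-1-[(tert-butyldimethylsilyl)oxy]-9-[(tert-butyldiphenylsilyl)oxy]-2-iodo-6-methyl-5-methylidenenon-2-en-4-ol
Product: 13 (5S)-3-{[(tert-butyldimethylsilyl)oxy]methyl}-5-{(3S)-6-[(tert-butyldiphenylsilyl)oxy]-3-methylhex-1-en-2-yl}furan-2(5H)-one
Conditions: PdCl2(PPh3)2 (5 mol%), CO (1 atm), Et3N, THF, rt
Reagents that add atoms: carbon monoxide, [C-]#[O+]
Why: Palladium-catalysed carbonylative lactonisation (oxidative addition of the vinyl iodide to zerovalent palladium, CO insertion, capture of the acylpalladium by the cis-disposed C6 hydroxyl) closes the butenolide, brings in C12 and creates the temporary first ring; room temperature and a weak base protect the γ-stereocentre C6.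

Step 9
Reactants: 13 (5S)-3-{[(tert-butyldimethylsilyl)oxy]methyl}-5-{(3S)-6-[(tert-butyldiphenylsilyl)oxy]-3-methylhex-1-en-2-yl}furan-2(5H)-one
Product: 14 (5S)-3-(bromomethyl)-5-{(3S)-6-[(tert-butyldiphenylsilyl)oxy]-3-methylhex-1-en-2-yl}furan-2(5H)-one
Conditions: Ph3PBr2, CH2Cl2, 0 °C to rt
Reagents that add atoms: triphenylphosphine dibromide, Br[P+](c1ccccc1)(c1ccccc1)c1ccccc1.[Br-]
Why: Bromophosphonium activation of the allylic TBS ether oxygen and SN2 displacement by bromide should convert it directly into the allylic bromide, while the bulkier and less Lewis-basic TBDPS ether is expected to stay in place.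

Step 10
Reactants: 15 3-methylbut-3-en-1-ol
Product: 16 3-methylbut-3-enal
Conditions: Dess–Martin periodinane, NaHCO3, CH2Cl2, 0 °C; filtered cold and the solution used at once
Reagents that add atoms: none
Why: Dess–Martin oxidation of a primary alcohol under buffered, non-basic conditions; the β,γ-unsaturated aldehyde is kept cold and dilute and used immediately so that the double bond does not migrate into conjugation.

Step 11
Reactants: 14 (5S)-3-(bromomethyl)-5-{(3S)-6-[(tert-butyldiphenylsilyl)oxy]-3-methylhex-1-en-2-yl}furan-2(5H)-one; 16 3-methylbut-3-enal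
Product: 18 (4R,5S)-5-{(3S)-6-[(tert-butyldiphenylsilyl)oxy]-3-methylhex-1-en-2-yl}-4-[(1S)-1-hydroxy-3-methylbut-3-en-1-yl]-3-methylideneoxolan-2-one, via allylchromium dichloride 17 (not isolated)
Conditions: CrCl2 (4 equiv), THF, 0 °C to rt; aq. NH4Cl
Reagents that add atoms: none
Why: Hiyama–Nozaki (CrCl2-mediated Barbier) allylation in which the allylchromium reacts through its γ-carbon C7 in a closed six-membered chair transition state: the ring-locked E geometry gives the anti adduct (C8 S), attack anti to the C6 substituent of the butenolide sets C7 trans to it (R), and the allylic transposition unveils the C11=C13 exo-methylene.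

Step 12
Reactants: 18 (4R,5S)-5-{(3S)-6-[(tert-butyldiphenylsilyl)oxy]-3-methylhex-1-en-2-yl}-4-[(1S)-1-hydroxy-3-methylbut-3-en-1-yl]-3-methylideneoxolan-2-one
Product: 19 (4S,5S)-5-{(3S)-6-[(tert-butyldiphenylsilyl)oxy]-3-methylhex-1-en-2-yl}-4-[(1S)-1-(methanesulfonyloxy)-3-methylbut-3-en-1-yl]-3-methylideneoxolan-2-one
Conditions: MsCl, Et3N, CH2Cl2, -20 °C
Reagents that add atoms: methanesulfonyl chloride, CS(=O)(=O)Cl
Why: Sulfonylation of the only free hydroxyl turns the C8 oxygen, which was formed with the configuration opposite to the one needed, into a leaving group (the change of the C7 descriptor is a priority effect only).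

Step 13
Reactants: 19 (4S,5S)-5-{(3S)-6-[(tert-butyldiphenylsilyl)oxy]-3-methylhex-1-en-2-yl}-4-[(1S)-1-(methanesulfonyloxy)-3-methylbut-3-en-1-yl]-3-methylideneoxolan-2-one
Product: 21 (4S,5R)-4-{(1S,3S)-6-[(tert-butyldiphenylsilyl)oxy]-1-hydroxy-3-methyl-2-methylidenehexyl}-3-methylidene-5-(2-methylprop-2-en-1-yl)oxolan-2-one, via seco-carboxylate 20 (not isolated)
Conditions: LiOH·H2O (1.3 equiv), THF/H2O, 0 °C; then NaH2PO4 buffer to pH 7–8, 40 °C
Reagents that add atoms: lithium hydroxide, [Li+].[OH-]
Why: Hydroxide opens the γ-lactone and the liberated C12 carboxylate displaces the C8 methanesulfonate in an intramolecular SN2 reaction (5-exo-tet lactonisation with inversion), which corrects C8 to R, moves the lactone from O6 to O8 with the cis relationship of the target and frees the C6 hydroxyl.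

Step 14
Reactants: 21 (4S,5R)-4-{(1S,3S)-6-[(tert-butyldiphenylsilyl)oxy]-1-hydroxy-3-methyl-2-methylidenehexyl}-3-methylidene-5-(2-methylprop-2-en-1-yl)oxolan-2-one
Product: 22 (3aS,4S,7aR)-5-{(2S)-5-[(tert-butyldiphenylsilyl)oxy]pentan-2-yl}-4-hydroxy-6-methyl-3-methylidene-3a,4,7,7a-tetrahydro-1-benzofuran-2(3H)-one
Conditions: RuCl2[1,3-bis(2-methylphenyl)imidazolidin-2-ylidene](=CH-C6H4-2-OiPr) (10 mol%), 1,4-benzoquinone (20 mol%), toluene (0.005 M), 80 °C, argon sparge
Reagents that add atoms: none
Why: Ring-closing olefin metathesis by the metallacyclobutane mechanism: the ruthenium methylidene loads onto the less hindered methallyl olefin of the C8 arm, the resulting disubstituted alkylidene undergoes intramolecular [2+2] cycloaddition with the C5 methylidene, and cycloreversion releases ethylene and forges the C5=C10 double bond. The closest known reaction type is ring-closing metathesis of two 1,1-disubstituted olefins to tetrasubstituted cyclohexenes with N-heterocyclic-carbene ruthenium catalysts whose N-aryl groups are reduced to 2-methylphenyl. The one ring that closes is the six-membered carbocycle C5–C6–C7–C8–C9–C10, annulated cis onto the lactone, by loss of the two terminal CH2 groups. No stereocentre is created: C4, C6, C7 and C8 are carried through unchanged and the cis ring fusion is dictated by the cis-β,γ-disubstituted lactone of 21. The step needs site selectivity among three 1,1-disubstituted olefins and must avoid ruthenium-hydride isomerisation of the allylic alcohol: the electron-poor C11=C13 olefin is a poor partner and could only close to a bridgehead olefin or a four-membered ring, the lactone holds the reacting arms syn, and benzoquinone plus removal of ethylene suppress hydride pathways and reversibility.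

Step 15
Reactants: 22 (3aS,4S,7aR)-5-{(2S)-5-[(tert-butyldiphenylsilyl)oxy]pentan-2-yl}-4-hydroxy-6-methyl-3-methylidene-3a,4,7,7a-tetrahydro-1-benzofuran-2(3H)-one
Product: 23 (3aS,4S,7aR)-4-hydroxy-5-[(2S)-5-hydroxypentan-2-yl]-6-methyl-3-methylidene-3a,4,7,7a-tetrahydro-1-benzofuran-2(3H)-one
Conditions: HF·pyridine, THF/pyridine, 0 °C to rt
Reagents that add atoms: none
Why: Fluoride-mediated cleavage of the silyl ether under buffered acidic conditions that spare the α-methylene lactone and the allylic alcohol.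

Step 16
Reactants: 23 (3aS,4S,7aR)-4-hydroxy-5-[(2S)-5-hydroxypentan-2-yl]-6-methyl-3-methylidene-3a,4,7,7a-tetrahydro-1-benzofuran-2(3H)-one
Product: 24 (3aR,4S,7aR)-6-methyl-3-methylidene-5-{(2S)-5-[(2-methylpropanoyl)oxy]pentan-2-yl}-2-oxo-2,3,3a,4,7,7a-hexahydro-1-benzofuran-4-yl 2-methylpropanoate
Conditions: (iPrCO)2O, Et3N, DMAP (cat.), CH2Cl2, 0 °C to rt
Reagents that add atoms: isobutyric anhydride, CC(C)C(=O)OC(=O)C(C)C
Why: DMAP-catalysed acylation (acylpyridinium transfer) esterifies the primary C1 and the secondary allylic C6 hydroxyl in one operation with retention at C6 (the C7 descriptor changes from S to R by priority only).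

**Compound list**

1 | (S)-citronellal, (3S)-3,7-dimethyloct-6-enal | O=CC[C@@H](C)CCC=C(C)C | starting material
2 | (6S)-8,8-dimethoxy-2,6-dimethyloct-2-ene | COC(OC)C[C@@H](C)CCC=C(C)C | intermediate
3 | (4S)-6,6-dimethoxy-4-methylhexanal (not isolated) | COC(OC)C[C@@H](C)CCC=O | intermediate
4 | (4S)-6,6-dimethoxy-4-methylhexan-1-ol | COC(OC)C[C@@H](C)CCCO | intermediate
5 | tert-butyl{[(4S)-6,6-dimethoxy-4-methylhexyl]oxy}diphenylsilane | COC(OC)C[C@@H](C)CCCO[Si](c1ccccc1)(c1ccccc1)C(C)(C)C | intermediate
6 | (3S)-6-[(tert-butyldiphenylsilyl)oxy]-3-methylhexanal | O=CC[C@@H](C)CCCO[Si](c1ccccc1)(c1ccccc1)C(C)(C)C | intermediate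
7 | (3S)-6-[(tert-butyldiphenylsilyl)oxy]-3-methyl-2-methylidenehexanal | C=C(C=O)[C@@H](C)CCCO[Si](c1ccccc1)(c1ccccc1)C(C)(C)C | intermediate
8 | tert-butyldimethyl(prop-2-yn-1-yloxy)silane | C#CCO[Si](C)(C)C(C)(C)C | starting material
9 | {3-[(tert-butyldimethylsilyl)oxy]prop-1-yn-1-yl}(methyl)zinc (not isolated) | C[Zn]C#CCO[Si](C)(C)C(C)(C)C | intermediate
10 | (4R,6S)-1-[(tert-butyldimethylsilyl)oxy]-9-[(tert-butyldiphenylsilyl)oxy]-6-methyl-5-methylidenenon-2-yn-4-ol | C=C([C@@H](C)CCCO[Si](c1ccccc1)(c1ccccc1)C(C)(C)C)[C@@H](O)C#CCO[Si](C)(C)C(C)(C)C | intermediate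
11 | sodium cyclic alkoxy(vinyl)alanate of 10: five-membered ring O–Al–C=C–C6, aluminium on the alkene carbon that bears CH2OTBS, two 2-methoxyethoxy ligands (not isolated) | [Na+].C=C([C@@H](C)CCCO[Si](c1ccccc1)(c1ccccc1)C(C)(C)C)[C@H]1O[Al-](OCCOC)(OCCOC)C(CO[Si](C)(C)C(C)(C)C)=C1 | intermediate
12 | (2Z,4S,6S)-1-[(tert-butyldimethylsilyl)oxy]-9-[(tert-butyldiphenylsilyl)oxy]-2-iodo-6-methyl-5-methylidenenon-2-en-4-ol | C=C([C@@H](C)CCCO[Si](c1ccccc1)(c1ccccc1)C(C)(C)C)[C@@H](O)/C=C(\I)CO[Si](C)(C)C(C)(C)C | intermediate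
13 | (5S)-3-{[(tert-butyldimethylsilyl)oxy]methyl}-5-{(3S)-6-[(tert-butyldiphenylsilyl)oxy]-3-methylhex-1-en-2-yl}furan-2(5H)-one | O=C1O[C@H](C(=C)[C@@H](C)CCCO[Si](c2ccccc2)(c2ccccc2)C(C)(C)C)C=C1CO[Si](C)(C)C(C)(C)C | intermediate
14 | (5S)-3-(bromomethyl)-5-{(3S)-6-[(tert-butyldiphenylsilyl)oxy]-3-methylhex-1-en-2-yl}furan-2(5H)-one | O=C1O[C@H](C(=C)[C@@H](C)CCCO[Si](c2ccccc2)(c2ccccc2)C(C)(C)C)C=C1CBr | intermediate
15 | 3-methylbut-3-en-1-ol | C=C(C)CCO | starting material
16 | 3-methylbut-3-enal | C=C(C)CC=O | intermediate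
17 | allylchromium dichloride derived from 14, CrCl2 on the former CH2Br carbon (not isolated) | O=C1O[C@H](C(=C)[C@@H](C)CCCO[Si](c2ccccc2)(c2ccccc2)C(C)(C)C)C=C1C[Cr](Cl)Cl | intermediate
18 | (4R,5S)-5-{(3S)-6-[(tert-butyldiphenylsilyl)oxy]-3-methylhex-1-en-2-yl}-4-[(1S)-1-hydroxy-3-methylbut-3-en-1-yl]-3-methylideneoxolan-2-one | C=C1C(=O)O[C@H](C(=C)[C@@H](C)CCCO[Si](c2ccccc2)(c2ccccc2)C(C)(C)C)[C@H]1[C@@H](O)CC(C)=C | intermediate
19 | (4S,5S)-5-{(3S)-6-[(tert-butyldiphenylsilyl)oxy]-3-methylhex-1-en-2-yl}-4-[(1S)-1-(methanesulfonyloxy)-3-methylbut-3-en-1-yl]-3-methylideneoxolan-2-one | C=C1C(=O)O[C@H](C(=C)[C@@H](C)CCCO[Si](c2ccccc2)(c2ccccc2)C(C)(C)C)[C@H]1[C@@H](OS(C)(=O)=O)CC(C)=C | intermediate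
20 | lithium (3S,4S)-3-{(1S,3S)-6-[(tert-butyldiphenylsilyl)oxy]-1-hydroxy-3-methyl-2-methylidenehexyl}-4-(methanesulfonyloxy)-6-methyl-2-methylidenehept-6-enoate (not isolated) | [Li+].[O-]C(=O)C(=C)[C@@H]([C@H](O)C(=C)[C@@H](C)CCCO[Si](c1ccccc1)(c1ccccc1)C(C)(C)C)[C@@H](OS(C)(=O)=O)CC(C)=C | intermediate
21 | (4S,5R)-4-{(1S,3S)-6-[(tert-butyldiphenylsilyl)oxy]-1-hydroxy-3-methyl-2-methylidenehexyl}-3-methylidene-5-(2-methylprop-2-en-1-yl)oxolan-2-one | C=C1C(=O)O[C@H](CC(C)=C)[C@@H]1[C@H](O)C(=C)[C@@H](C)CCCO[Si](c2ccccc2)(c2ccccc2)C(C)(C)C | intermediate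
22 | (3aS,4S,7aR)-5-{(2S)-5-[(tert-butyldiphenylsilyl)oxy]pentan-2-yl}-4-hydroxy-6-methyl-3-methylidene-3a,4,7,7a-tetrahydro-1-benzofuran-2(3H)-one | C=C1C(=O)O[C@@H]2CC(C)=C([C@@H](C)CCCO[Si](c3ccccc3)(c3ccccc3)C(C)(C)C)[C@@H](O)[C@H]12 | intermediate
23 | (3aS,4S,7aR)-4-hydroxy-5-[(2S)-5-hydroxypentan-2-yl]-6-methyl-3-methylidene-3a,4,7,7a-tetrahydro-1-benzofuran-2(3H)-one | C=C1C(=O)O[C@@H]2CC(C)=C([C@@H](C)CCCO)[C@@H](O)[C@H]12 | intermediate
24 | (3aR,4S,7aR)-6-methyl-3-methylidene-5-{(2S)-5-[(2-methylpropanoyl)oxy]pentan-2-yl}-2-oxo-2,3,3a,4,7,7a-hexahydro-1-benzofuran-4-yl 2-methylpropanoate | C=C1C(=O)O[C@@H]2CC(C)=C([C@@H](C)CCCOC(=O)C(C)C)[C@@H](OC(=O)C(C)C)[C@H]12 | target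

**Step count and risks**

Total step count: 16. Longest linear sequence: 15 (steps 1–9 and 11–16, from 1).

Steps most likely to fail:

1. Step 14 (key ring closure). The ruthenacyclobutane has to form at the C5 methylidene, which is flanked by two branched carbons (C4 and C6). If that stalls, intermolecular dimerisation through the methallyl olefin and ruthenium-hydride isomerisation of the free allylic alcohol to a methyl ketone would take over. The fallback changes both the substrate and the catalyst family. It sets out from 21: the C6 hydroxyl is silylated (Et3SiOTf, 2,6-lutidine, CH2Cl2, -78 °C) to the O6-triethylsilyl ether of 21, F1. F1 is cyclised with the more reactive early-metal alkylidene Mo(=CHCMe2Ph)(=N-2,6-iPr2C6H3)[OC(CF3)2CH3]2 (benzene, 55 °C), which needs a substrate without free hydroxyl, to the O6-triethylsilyl ether of 22, F2. HF·pyridine then removes both silyl groups, and the route is rejoined at 23.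

2. Step 13 (invertive lactone transfer). On the flexible chain, E2 loss of methanesulfonate toward the allylic C9 position, or intermolecular hydrolysis, may outrun the 5-exo-tet closure. The fallback reverses the order of events and sets out from 19. The carbocycle is closed first with the ruthenium catalyst of step 14, giving the trans-fused bicyclic 6,12-lactone mesylate F3 (lactone oxygen on C6, methanesulfonate on C8). LiOH (THF/H2O, 0 °C to rt) then opens the strained trans-fused lactone to the cyclic seco-carboxylate F4 (not isolated). Its carboxylate displaces the ring-bound C8 methanesulfonate with inversion, now also driven by relief of the trans ring fusion, and the route is rejoined at 22.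

3. Step 11 (Barbier union). Lewis-acidic trivalent chromium salts may move the β,γ-double bond of aldehyde 16 into conjugation or cause its self-condensation before C–C bond formation, and a competing open transition state would erode the anti selectivity. The fallback replaces the in situ organochromium by an isolable allylboron reagent and sets out from 14. Borylation catalysed by Pd2(dba)3 with B2pin2 (toluene, 50 °C) gives the primary allylboronate F5. Thermal allylboration of 16 (toluene, 60 °C, no metal salt) passes through the same closed chair, so the anti and trans sense should be unchanged; aqueous work-up of the borate returns to the route at 18.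

**Further compounds**

F1 | step 14 | O6-triethylsilyl ether of 21 (bis-silyl triene lactone) | C=C1C(=O)O[C@H](CC(C)=C)[C@@H]1[C@H](O[Si](CC)(CC)CC)C(=C)[C@@H](C)CCCO[Si](c2ccccc2)(c2ccccc2)C(C)(C)C
F2 | step 14 | O6-triethylsilyl ether of 22 (bicyclic bis-silyl ether) | C=C1C(=O)O[C@@H]2CC(C)=C([C@@H](C)CCCO[Si](c3ccccc3)(c3ccccc3)C(C)(C)C)[C@@H](O[Si](CC)(CC)CC)[C@H]12
F3 | step 13 | trans-fused bicyclic 6,12-lactone from ring closure of 19, methanesulfonate on C8 | C=C1C(=O)O[C@@H]2C([C@@H](C)CCCO[Si](c3ccccc3)(c3ccccc3)C(C)(C)C)=C(C)C[C@H](OS(C)(=O)=O)[C@@H]12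
F4 | step 13 | lithium seco-carboxylate of F3: cyclohexene with free C6 hydroxyl, C8 methanesulfonate and C7 acrylate (not isolated) | [Li+].[O-]C(=O)C(=C)[C@H]1[C@H](O)C([C@@H](C)CCCO[Si](c2ccccc2)(c2ccccc2)C(C)(C)C)=C(C)C[C@@H]1OS(C)(=O)=O
F5 | step 11 | pinacol allylboronate of 14 (Bpin in place of Br) | O=C1O[C@H](C(=C)[C@@H](C)CCCO[Si](c2ccccc2)(c2ccccc2)C(C)(C)C)C=C1CB1OC(C)(C)C(C)(C)O1
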